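The route rests on cutting ring C of the dihydroflavonol at O1–C2 and C3–C4. The feature exploited is that O1 and C4 both sit on ring A, so ring C can be stitched on between them, while C2 bears ring B, whose 4′-hydroxyl turns a C2=C3 styrene into a C3 nucleophile. A chiral phosphoric acid unites a ring A methoxy ortho-quinone methide, released from a salicylaldehyde dimethyl acetal, with the (E)-enol acetate of the ring B arylacetaldehyde; this one operation forms both bonds, closes ring C and sets C2 and C3 trans. The precursors are hydroxy acetal 5 and free-phenol enol acetate 13, the latter made geometrically pure by a stereoretentive CuBr-catalysed coupling.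

Key step: step 9

Abbreviations: prenyl = 3-methylbut-2-en-1-yl; MOM = methoxymethyl; TRIP = 3,3′-bis(2,4,6-triisopropylphenyl)-1,1′-binaphthalene-2,2′-diyl hydrogen phosphate.

The phosphoric acid enantiomer that delivers adduct 16 with the configuration shown is used in step 9.

Remark: C3 is labelled S in 16, 17 and 18 and R in 19 and 20 only because the CIP rank of C4 relative to C2 changes on oxidation; the 2,3-trans arrangement in space is the same throughout.

Step 1
Reactants: 1 2,4-dihydroxybenzaldehyde; 2 prenyl bromide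
Product: 3 2,4-dihydroxy-3-prenylbenzaldehyde
Conditions: KOH (aq), 0 °C to rt
Reagents that add atoms: none
Why: Phenoxide C-alkylation in water (the solvated oxygen is a poor nucleophile) places the prenyl group mainly at C3, the position activated by both hydroxyls, so the 3-prenyl aldehyde is reached in one operation of modest efficiency, the 5-prenyl and O-prenyl isomers being removed by chromatography.

Step 2
Reactants: 3 2,4-dihydroxy-3-prenylbenzaldehyde
Product: 4 2-hydroxy-4-(methoxymethoxy)-3-prenylbenzaldehyde
Conditions: MOMCl (1.1 equiv), K2CO3, acetone, rt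
Reagents that add atoms: chloromethyl methyl ether, COCCl
Why: Williamson etherification is selective for the 4-hydroxyl because the 2-hydroxyl is hydrogen-bonded to the aldehyde and shielded by the prenyl group.

Step 3
Reactants: 4 2-hydroxy-4-(methoxymethoxy)-3-prenylbenzaldehyde
Product: 5 2-(dimethoxymethyl)-5-(methoxymethoxy)-6-prenylphenol
Conditions: HC(OMe)3, PPTS (cat.), MeOH, rt; then Et3N
Reagents that add atoms: trimethyl orthoformate, COC(OC)OC
Why: Acid-catalysed acetalisation with the orthoester as dehydrating agent; the weak acid spares the MOM ether and the prenyl group, and the labile hydroxy acetal is quenched with Et3N, kept off silica and used directly.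

Step 4
Reactants: 6 4-iodophenol; 2 prenyl bromide
Product: 7 4-iodo-2,6-diprenylphenol
Conditions: 2 (2.2 equiv), NaOH (aq), rt
Reagents that add atoms: none
Why: Double ortho C-prenylation of the phenoxide in water, the para position being blocked by iodine, is a known phenoxide C-alkylation of para-halophenols; mono-prenylated and O-prenylated material is separated.

Step 5
Reactants: 7 4-iodo-2,6-diprenylphenol
Product: 8 5-iodo-2-(methoxymethoxy)-1,3-diprenylbenzene
Conditions: NaH, DMF, 0 °C; then MOMCl, 0 °C to rt
Reagents that add atoms: chloromethyl methyl ether, COCCl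
Why: Williamson etherification of the hindered sodium phenoxide; the MOM ether protects the oxidation-prone phenol through steps 6 and 7 and is inert to KHF2, which a silyl ether might not be.

Step 6
Reactants: 8 5-iodo-2-(methoxymethoxy)-1,3-diprenylbenzene; 9 vinylboronic acid pinacol ester
Product: 11 potassium (E)-trifluoro{2-[4-(methoxymethoxy)-3,5-diprenylphenyl]ethenyl}borate, via the (E)-alkenyl pinacol boronate 10 (not isolated)
Conditions: Pd[P(t-Bu)3]2 (5 mol %), i-Pr2NH, toluene, 80 °C; then KHF2 (aq), MeOH, rt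
Reagents that add atoms: potassium hydrogen difluoride, [K+].[F-].F
Why: Mizoroki–Heck arylation of the vinyl boronate with a bulky electron-rich phosphine and an amine base in the absence of water favours β-arylation over Suzuki coupling and gives the (E)-alkene by syn insertion and syn β-hydride elimination, the trisubstituted prenyl alkenes being inert; KHF2 then converts the pinacol ester into the crystalline trifluoroborate.

Step 7
Reactants: 11 potassium (E)-trifluoro{2-[4-(methoxymethoxy)-3,5-diprenylphenyl]ethenyl}borate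
Product: 12 (E)-2-[4-(methoxymethoxy)-3,5-diprenylphenyl]ethenyl acetate
Conditions: AcOH, CuBr (10 mol %), DMAP (20 mol %), 4 Å MS, O2 (1 atm), CH2Cl2, 40 °C
Reagents that add atoms: acetic acid, CC(=O)O
Why: CuBr-catalysed oxidative C–O coupling of alkenyl trifluoroborates with carboxylic acids (Chan–Lam type) proceeds with retention of alkene geometry, so the (E)-enol acetate is obtained free of the (Z)-isomer, which enolisation and acetylation of the arylacetaldehyde could not guarantee.

Step 8
Reactants: 12 (E)-2-[4-(methoxymethoxy)-3,5-diprenylphenyl]ethenyl acetate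
Product: 13 (E)-2-(4-hydroxy-3,5-diprenylphenyl)ethenyl acetate
Conditions: ZnBr2, n-PrSH, CH2Cl2, 0 °C, 10 min
Reagents that add atoms: none
Why: Lewis acid-assisted MOM ether cleavage, in which ZnBr2 activates the acetal and the soft thiol takes up the methoxymethyl group, is complete within minutes at 0 °C and leaves the enol acetate and the prenyl groups intact, unlike protic acid.

Step 9
Reactants: 5 2-(dimethoxymethyl)-5-(methoxymethoxy)-6-prenylphenol; 13 (E)-2-(4-hydroxy-3,5-diprenylphenyl)ethenyl acetate
Product: 16 (2R,3S)-2-(4-hydroxy-3,5-diprenylphenyl)-4-methoxy-7-(methoxymethoxy)-8-prenyl-3,4-dihydro-2H-chromen-3-yl acetate (2,3-trans; both C4 epimers), via the methoxy ortho-quinone methide 14 (not isolated), via the para-quinone methide adduct 15 (not isolated)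
Conditions: TRIP (10 mol %, antipode chosen for (2R,3S)-16), 5 Å MS, toluene, −30 °C
Reagents that add atoms: none
Why: Proposed new method: the phosphoric acid should ionise acetal 5 by loss of methanol to the methoxy ortho-quinone methide 14 held on the phosphate, C3 of the enol acetate (the carbon remote from ring B, made nucleophilic by the para-hydroxyl push, which outweighs the weak donation of the acetoxy oxygen) adds to the methide carbon to forge C3–C4, and the resulting para-quinone methide 15 is closed at C2 by the regenerated ring A phenol (O1–C2), which amounts to a stepwise inverse-electron-demand hetero-Diels–Alder reaction. The closest known reactions are chiral phosphoric acid-catalysed [4+2] cycloadditions of ortho-quinone methides with hydroxystyrenes and achiral acid-promoted cycloadditions of salicylaldehyde acetals with styrenes; an alkoxy quinone methide paired with an enol ester under asymmetric catalysis is without precedent. Ring C closes by a 6-exo-trig oxa-1,6-addition. C3 is set in the C–C bond formation by the catalyst, which binds the quinone methide oxygen and the ring B hydroxyl and so exposes one face of the geometrically pure (E)-alkene; C2 is then set relative to C3 in a chair-like closure with aryl and acetoxy both equatorial (2,3-trans, also the thermodynamic outcome if the oxa-addition is reversible), while C4 is uncontrolled and is erased in step 12. The step needs regioselectivity (secured by the para-hydroxyl and the poorly donating ester oxygen), chemoselectivity over the three prenyl alkenes (far less nucleophilic and not activated by hydrogen bonding, and left alone by a weak acid at low temperature) and enantiofacial control, and the sieves take up the methanol so that it cannot intercept 15.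

Step 10
Reactants: 16 (2R,3S)-2-(4-hydroxy-3,5-diprenylphenyl)-4-methoxy-7-(methoxymethoxy)-8-prenyl-3,4-dihydro-2H-chromen-3-yl acetate (both C4 epimers)
Product: 17 (2R,3S)-2-(4-acetoxy-3,5-diprenylphenyl)-4-methoxy-7-(methoxymethoxy)-8-prenyl-3,4-dihydro-2H-chromen-3-yl acetate (both C4 epimers)
Conditions: Ac2O, pyridine, DMAP (cat.), CH2Cl2, 0 °C to rt
Reagents that add atoms: acetic anhydride, CC(=O)OC(C)=O
Why: DMAP-catalysed acetylation of the only free hydroxyl caps the hindered, easily oxidised ring B phenol before the oxidation and, by weakening the donor ability of ring B, suppresses ionisation of the O1–C2 bond in the next two steps.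

Step 11
Reactants: 17 (2R,3S)-2-(4-acetoxy-3,5-diprenylphenyl)-4-methoxy-7-(methoxymethoxy)-8-prenyl-3,4-dihydro-2H-chromen-3-yl acetate (both C4 epimers)
Product: 18 (2R,3S)-2-(4-acetoxy-3,5-diprenylphenyl)-4-hydroxy-7-(methoxymethoxy)-8-prenyl-3,4-dihydro-2H-chromen-3-yl acetate (both C4 epimers)
Conditions: TsOH·H2O (20 mol %), THF/H2O (4:1), rt
Reagents that add atoms: water, O
Why: SN1 solvolysis of the benzylic methyl ether: the C4 cation is stabilised by O1 (ortho) and O7 (para) so strongly that weak aqueous acid suffices, acetoxonium participation by the C3 acetate should not compete, both C4 epimers converge on the alcohol, and the aryl MOM ether and the esters survive.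

Step 12
Reactants: 18 (2R,3S)-2-(4-acetoxy-3,5-diprenylphenyl)-4-hydroxy-7-(methoxymethoxy)-8-prenyl-3,4-dihydro-2H-chromen-3-yl acetate (both C4 epimers)
Product: 19 (2R,3R)-2-(4-acetoxy-3,5-diprenylphenyl)-7-(methoxymethoxy)-4-oxo-8-prenyl-3,4-dihydro-2H-chromen-3-yl acetate
Conditions: Dess–Martin periodinane, pyridine, CH2Cl2, 0 °C to rt
Reagents that add atoms: none
Why: Dess–Martin oxidation of the secondary benzylic alcohol, buffered by pyridine, gives the aryl ketone without touching prenyl, MOM or ester groups and erases the uncontrolled C4 stereocentre.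

Step 13
Reactants: 19 (2R,3R)-2-(4-acetoxy-3,5-diprenylphenyl)-7-(methoxymethoxy)-4-oxo-8-prenyl-3,4-dihydro-2H-chromen-3-yl acetate
Product: 20 (2R,3R)-3,7-dihydroxy-2-(4-hydroxy-3,5-diprenylphenyl)-8-prenyl-2,3-dihydro-4H-chromen-4-one (CNP0316331.1)
Conditions: HCl (1.25 M in MeOH), 40 °C
Reagents that add atoms: none
Why: Acid-catalysed methanolysis cleaves the MOM acetal and transesterifies both acetates in one operation; acid is chosen because base would open ring C through the C3 enolate and erode C2 and C3, and the mild temperature keeps the ortho-prenyl phenols from cyclising to chromans.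

Compound list
1 | 2,4-dihydroxybenzaldehyde | O=Cc1ccc(O)cc1O | starting material
2 | prenyl bromide (1-bromo-3-methylbut-2-ene) | CC(C)=CCBr | starting material
3 | 2,4-dihydroxy-3-prenylbenzaldehyde | O=Cc1ccc(O)c(CC=C(C)C)c1O | intermediate
4 | 2-hydroxy-4-(methoxymethoxy)-3-prenylbenzaldehyde | O=Cc1ccc(OCOC)c(CC=C(C)C)c1O | intermediate
5 | 2-(dimethoxymethyl)-5-(methoxymethoxy)-6-prenylphenol | COC(OC)c1ccc(OCOC)c(CC=C(C)C)c1O | intermediate
6 | 4-iodophenol | Oc1ccc(I)cc1 | starting material
7 | 4-iodo-2,6-diprenylphenol | CC(C)=CCc1cc(I)cc(CC=C(C)C)c1O | intermediate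
8 | 5-iodo-2-(methoxymethoxy)-1,3-diprenylbenzene | COCOc1c(CC=C(C)C)cc(I)cc1CC=C(C)C | intermediate
9 | vinylboronic acid pinacol ester (2-ethenyl-4,4,5,5-tetramethyl-1,3,2-dioxaborolane) | C=CB1OC(C)(C)C(C)(C)O1 | starting material
10 | 2-{(E)-2-[4-(methoxymethoxy)-3,5-diprenylphenyl]ethenyl}-4,4,5,5-tetramethyl-1,3,2-dioxaborolane | COCOc1c(CC=C(C)C)cc(/C=C/B2OC(C)(C)C(C)(C)O2)cc1CC=C(C)C | intermediate (not isolated)
11 | potassium (E)-trifluoro{2-[4-(methoxymethoxy)-3,5-diprenylphenyl]ethenyl}borate | COCOc1c(CC=C(C)C)cc(/C=C/[B-](F)(F)F)cc1CC=C(C)C.[K+] | intermediate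
12 | (E)-2-[4-(methoxymethoxy)-3,5-diprenylphenyl]ethenyl acetate | CC(=O)O/C=C/c1cc(CC=C(C)C)c(OCOC)c(CC=C(C)C)c1 | intermediate
13 | (E)-2-(4-hydroxy-3,5-diprenylphenyl)ethenyl acetate | CC(=O)O/C=C/c1cc(CC=C(C)C)c(O)c(CC=C(C)C)c1 | intermediate
14 | (6E)-6-(methoxymethylidene)-3-(methoxymethoxy)-2-prenylcyclohexa-2,4-dien-1-one | CO/C=C1/C(=O)C(CC=C(C)C)=C(OCOC)C=C1 | intermediate (not isolated)
15 | (2R)-1-[2-hydroxy-4-(methoxymethoxy)-3-prenylphenyl]-1-methoxy-3-(4-oxo-3,5-diprenylcyclohexa-2,5-dien-1-ylidene)propan-2-yl acetate (both epimers at the methoxy-bearing carbon) | CC(C)=CCC1=CC(=C[C@@H](OC(C)=O)C(OC)c2ccc(OCOC)c(CC=C(C)C)c2O)C=C(CC=C(C)C)C1=O | intermediate (not isolated)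
16 | (2R,3S)-2-(4-hydroxy-3,5-diprenylphenyl)-4-methoxy-7-(methoxymethoxy)-8-prenyl-3,4-dihydro-2H-chromen-3-yl acetate (2,3-trans; both C4 epimers) | CC(C)=CCc1cc([C@H]2Oc3c(ccc(OCOC)c3CC=C(C)C)C(OC)[C@@H]2OC(C)=O)cc(CC=C(C)C)c1O | intermediate
17 | (2R,3S)-2-(4-acetoxy-3,5-diprenylphenyl)-4-methoxy-7-(methoxymethoxy)-8-prenyl-3,4-dihydro-2H-chromen-3-yl acetate (both C4 epimers) | CC(C)=CCc1cc([C@H]2Oc3c(ccc(OCOC)c3CC=C(C)C)C(OC)[C@@H]2OC(C)=O)cc(CC=C(C)C)c1OC(C)=O | intermediate
18 | (2R,3S)-2-(4-acetoxy-3,5-diprenylphenyl)-4-hydroxy-7-(methoxymethoxy)-8-prenyl-3,4-dihydro-2H-chromen-3-yl acetate (both C4 epimers) | CC(C)=CCc1cc([C@H]2Oc3c(ccc(OCOC)c3CC=C(C)C)C(O)[C@@H]2OC(C)=O)cc(CC=C(C)C)c1OC(C)=O | intermediate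
19 | (2R,3R)-2-(4-acetoxy-3,5-diprenylphenyl)-7-(methoxymethoxy)-4-oxo-8-prenyl-3,4-dihydro-2H-chromen-3-yl acetate | CC(C)=CCc1cc([C@H]2Oc3c(ccc(OCOC)c3CC=C(C)C)C(=O)[C@@H]2OC(C)=O)cc(CC=C(C)C)c1OC(C)=O | intermediate
20 | (2R,3R)-3,7-dihydroxy-2-(4-hydroxy-3,5-diprenylphenyl)-8-prenyl-2,3-dihydro-4H-chromen-4-one (CNP0316331.1) | CC(C)=CCc1cc([C@H]2Oc3c(ccc(O)c3CC=C(C)C)C(=O)[C@@H]2O)cc(CC=C(C)C)c1O | target

Total step count: 13.
Longest linear sequence: 10 steps (6 to 20, steps 4 to 13).

Steps most likely to fail

1. Step 9. The ionised acetal may condense with itself or attack a prenyl alkene instead of the enol acetate, the enol acetate may react at the wrong carbon, or the catalyst may give poor facial selectivity. The fallback uses known chemistry, sets out from 8 and 2, and returns to the route at 20. Purchased 2,4-dihydroxyacetophenone F1 is C-prenylated with 2 as in step 1 to 2,4-dihydroxy-3-prenylacetophenone F2 and protected twice (NaH, MOMCl, DMF) to 2,4-bis(methoxymethoxy)-3-prenylacetophenone F3. Iodide 8 undergoes iodine–lithium exchange (n-BuLi, THF, −78 °C) and formylation with DMF to 4-(methoxymethoxy)-3,5-diprenylbenzaldehyde F4. Claisen–Schmidt condensation (KOH, EtOH) should give (E)-1-[2,4-bis(methoxymethoxy)-3-prenylphenyl]-3-[4-(methoxymethoxy)-3,5-diprenylphenyl]prop-2-en-1-one F5. Juliá–Colonna epoxidation (poly-L-leucine, urea–H2O2, DBU, THF) attacks only the enone and should give [2,4-bis(methoxymethoxy)-3-prenylphenyl]{(2R,3S)-3-[4-(methoxymethoxy)-3,5-diprenylphenyl]oxiran-2-yl}methanone F6. HCl in MeOH then removes the three MOM groups, and the freed 2′-hydroxyl opens the epoxide at the benzylic carbon to give 20; C3 keeps the epoxide configuration and C2 settles trans.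

2. Step 11. The C3 acetate may participate at the C4 cation and migrate to O4, or the MOM group may be lost early. The fallback sets out from 17 and returns at 19: DDQ in CH2Cl2 and pH 7 buffer at 0 °C abstracts the C4 hydride (α to the methoxy group and benzylic to the dioxygenated ring A), and water converts the methoxy-stabilised cation into ketone 19 with loss of methanol. This is the oxidative cleavage known for electron-rich benzylic methyl ethers; it bypasses alcohol 18, and ring B, deactivated as its acetate, should not be attacked. This fallback makes no new compound (F0).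

3. Step 13. Ester methanolysis may be slow enough for acid-promoted cyclisation of the ortho-prenyl phenols onto their alkenes, or for epimerisation, to compete. The fallback sets out from 16 and returns at 20, replacing the esters by acetals so that the last step only cleaves MOM groups. K2CO3 in MeOH (harmless here because no ketone is present) removes the acetate to give (2R,3S)-2-(4-hydroxy-3,5-diprenylphenyl)-4-methoxy-7-(methoxymethoxy)-8-prenyl-3,4-dihydro-2H-chromen-3-ol F7. NaH and MOMCl protect both hydroxyls to give (2R,3S)-4-methoxy-3,7-bis(methoxymethoxy)-2-[4-(methoxymethoxy)-3,5-diprenylphenyl]-8-prenyl-3,4-dihydro-2H-chromene F8. Solvolysis as in step 11, now without a neighbouring ester, gives (2R,3S)-3,7-bis(methoxymethoxy)-2-[4-(methoxymethoxy)-3,5-diprenylphenyl]-8-prenyl-3,4-dihydro-2H-chromen-4-ol F9. Dess–Martin oxidation gives (2R,3R)-3,7-bis(methoxymethoxy)-2-[4-(methoxymethoxy)-3,5-diprenylphenyl]-8-prenyl-2,3-dihydro-4H-chromen-4-one F10, and brief treatment with HCl in MeOH gives 20.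

Further compounds
F1 | step 9 | 2,4-dihydroxyacetophenone (purchased) | CC(=O)c1ccc(O)cc1O
F2 | step 9 | 2,4-dihydroxy-3-prenylacetophenone | CC(=O)c1ccc(O)c(CC=C(C)C)c1O
F3 | step 9 | 2,4-bis(methoxymethoxy)-3-prenylacetophenone | CC(=O)c1ccc(OCOC)c(CC=C(C)C)c1OCOC
F4 | step 9 | 4-(methoxymethoxy)-3,5-diprenylbenzaldehyde | COCOc1c(CC=C(C)C)cc(C=O)cc1CC=C(C)C
F5 | step 9 | (E)-1-[2,4-bis(methoxymethoxy)-3-prenylphenyl]-3-[4-(methoxymethoxy)-3,5-diprenylphenyl]prop-2-en-1-one | COCOc1ccc(C(=O)/C=C/c2cc(CC=C(C)C)c(OCOC)c(CC=C(C)C)c2)c(OCOC)c1CC=C(C)C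
F6 | step 9 | [2,4-bis(methoxymethoxy)-3-prenylphenyl]{(2R,3S)-3-[4-(methoxymethoxy)-3,5-diprenylphenyl]oxiran-2-yl}methanone | COCOc1ccc(C(=O)[C@@H]2O[C@H]2c3cc(CC=C(C)C)c(OCOC)c(CC=C(C)C)c3)c(OCOC)c1CC=C(C)C
F0 | step 11 | none | none
F7 | step 13 | (2R,3S)-2-(4-hydroxy-3,5-diprenylphenyl)-4-methoxy-7-(methoxymethoxy)-8-prenyl-3,4-dihydro-2H-chromen-3-ol (both C4 epimers) | CC(C)=CCc1cc([C@H]2Oc3c(ccc(OCOC)c3CC=C(C)C)C(OC)[C@@H]2O)cc(CC=C(C)C)c1O
F8 | step 13 | (2R,3S)-4-methoxy-3,7-bis(methoxymethoxy)-2-[4-(methoxymethoxy)-3,5-diprenylphenyl]-8-prenyl-3,4-dihydro-2H-chromene (both C4 epimers) | CC(C)=CCc1cc([C@H]2Oc3c(ccc(OCOC)c3CC=C(C)C)C(OC)[C@@H]2OCOC)cc(CC=C(C)C)c1OCOC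
F9 | step 13 | (2R,3S)-3,7-bis(methoxymethoxy)-2-[4-(methoxymethoxy)-3,5-diprenylphenyl]-8-prenyl-3,4-dihydro-2H-chromen-4-ol (both C4 epimers) | CC(C)=CCc1cc([C@H]2Oc3c(ccc(OCOC)c3CC=C(C)C)C(O)[C@@H]2OCOC)cc(CC=C(C)C)c1OCOC
F10 | step 13 | (2R,3R)-3,7-bis(methoxymethoxy)-2-[4-(methoxymethoxy)-3,5-diprenylphenyl]-8-prenyl-2,3-dihydro-4H-chromen-4-one | CC(C)=CCc1cc([C@H]2Oc3c(ccc(OCOC)c3CC=C(C)C)C(=O)[C@@H]2OCOC)cc(CC=C(C)C)c1OCOC
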